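**Plan**

- Retrosynthesis: the O7–CH3 bond is cut first (late selective O-methylation). The C8–C1'' and C6–C1'' bonds of the two 3-methylbut-2-enyl groups are cut next, in one enzymatic operation, to (2S)-homoeriodictyol and dimethylallyl diphosphate. The O1–C2 bond is cut last, to an achiral chalcone made from commercial homoeriodictyol.
- Enabling feature: ring A is a phloroglucinol-type ring whose only two C–H carbons are C6 (between C5–OH and C7–OH) and C8 (between C7–OH and C8a–O1). They carry identical prenyl groups on a (2S)-flavanone, the acceptor class of flavonoid dimethylallyltransferases.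
- Forward: rings A and B are bought. Ring C is opened and reclosed enzymatically, both prenyl chains are then attached to the finished flavanone (C8, then C6), and the 7-O-methyl group is added last.
- Stereochemistry: C2 is the only stereocentre. Chalcone isomerase sets it as (S) in step 2, the (2S)-selective 8-prenyltransferase filters it again in step 4, and all later conditions are neutral or near neutral.
- Dimethylallyl diphosphate is made in one chemical step from prenyl bromide (side branch).

Key step: step 4

Assumption: commercial homoeriodictyol is treated as racemic (its optical purity is not reliable), so C2 is set inside the route; the three recombinant enzymes are counted as catalysts, not as steps.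

**Step 1**
Reactants: 1 racemic homoeriodictyol
Product: 2 homoeriodictyol chalcone
Conditions: 50% aq. KOH, Ar, rt, 10 min; poured onto ice/6 M HCl to pH 2; cold filtration; Sephadex LH-20 (MeOH) to remove residual 1, which is recycled
Reagents that add atoms: none
Why: Base-mediated E1cB retro-oxa-Michael opening of the flavanone, in which C3 deprotonation expels the C8a phenoxide and the conjugated chalcone polyanion is the resting state in concentrated alkali, so a fast cold acid quench should precipitate 2 before it recloses, as is known for 2',4',6'-trihydroxychalcones.

**Step 2**
Reactants: 2 homoeriodictyol chalcone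
Product: 3 (2S)-homoeriodictyol
Conditions: recombinant type I chalcone isomerase (Medicago sativa, from E. coli), 50 mM potassium phosphate pH 6.5, 5% DMSO, substrate ≤ 0.5 mM, 20 °C; EtOAc extraction
Reagents that add atoms: none
Why: Chalcone isomerase catalyses the 6-endo-trig intramolecular oxa-Michael addition of the 2'-phenoxide to the enone β-carbon in a pocket that exposes one face of the alkene, which sets C2 as (S) as in flavonoid biosynthesis, while pH 6.5 keeps the uncatalysed racemic closure slow against the near diffusion-limited enzyme.

**Step 3**
Reactants: 4 prenyl bromide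
Product: 6 dimethylallyl diphosphate triammonium salt, via tetrabutylammonium dimethylallyl diphosphate 5 (not isolated)
Conditions: (Bu4N)3HP2O7 (2 equiv), MeCN, 0 °C to rt; Dowex 50WX8 (NH4+ form), 25 mM NH4HCO3; lyophilisation; cellulose chromatography
Reagents that add atoms: tris(tetrabutylammonium) hydrogen diphosphate, CCCC[N+](CCCC)(CCCC)CCCC.CCCC[N+](CCCC)(CCCC)CCCC.CCCC[N+](CCCC)(CCCC)CCCC.OP(=O)([O-])OP(=O)([O-])[O-]; ammonium hydrogen carbonate, [NH4+].OC(=O)[O-]
Why: SN2 displacement of the primary allylic bromide by the diphosphate anion, held in acetonitrile as its lipophilic tetrabutylammonium salt (Davisson–Poulter diphosphorylation), followed by cation exchange to the water-soluble ammonium salt; attack at the unhindered primary carbon keeps the 3,3-dimethylallyl connectivity.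

**Step 4**
Reactants: 3 (2S)-homoeriodictyol; 6 dimethylallyl diphosphate triammonium salt (two portions, 2.7 equiv in all)
Product: 8 (2S)-6,8-diprenylhomoeriodictyol, via (2S)-8-prenylhomoeriodictyol 7 (not isolated)
Conditions: (i) flavanone 8-dimethylallyltransferase SfFPT (Sophora flavescens, yeast microsomes), 6 (1.2 equiv), MgCl2 10 mM, DTT 1 mM, Tris-HCl 50 mM pH 7.5, 5% DMSO, 30 °C, until 3 is consumed (HPLC); (ii) same vessel: C6-selective soluble prenyltransferase (7-DMATS type, Aspergillus fumigatus, His-tagged), 6 (1.5 equiv), CaCl2 5 mM, 30 °C; EtOAc extraction at pH 5; RP-HPLC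
Reagents that add atoms: none
Why: Each enzyme ionises its bound dimethylallyl diphosphate to an allyl cation–diphosphate ion pair held over ring A, the ring carbon attacks the primary C1 of the cation, and an active-site base removes the arenium proton to restore the aromatic ring. The closest known reaction type is the biocatalytic Friedel–Crafts C-dimethylallylation of (2S)-flavanones, established at C8 for plant membrane-bound transferases and at C6 for fungal soluble transferases of the dimethylallyltryptophan synthase family; here the two are run one after the other in one vessel. No ring is closed and no stereocentre is formed; C2 is carried through unchanged at pH 7.5, and the (2S) preference of the 8-transferase additionally filters out any (2R) material. The step needs C- over O-alkylation, ring A over the guaiacol ring B, normal over reverse attachment, and two transfers to two different carbons. These are secured by the substrate, since C8 and C6 are the only ring carbons flanked on both sides by oxygen-bearing carbons and are activated by the free 7-hydroxyl, and by the order of addition: the narrow plant enzyme acts first on a native-type acceptor, and the promiscuous soluble enzyme acts second, when C6 is the only ring-A carbon left.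

**Step 5**
Reactants: 8 (2S)-6,8-diprenylhomoeriodictyol
Product: 9 (2S)-5-hydroxy-2-(4-hydroxy-3-methoxyphenyl)-7-methoxy-6,8-bis(3-methylbut-2-enyl)chroman-4-one (CNP0260843.1)
Conditions: TMSCHN2 (1.05 equiv, 2 M in hexanes), toluene/MeOH 4:1, 0 °C to rt, no base; AcOH quench
Reagents that add atoms: (trimethylsilyl)diazomethane, C[Si](C)(C)C=[N+]=[N-]
Why: Diazoalkane O-methylation (proton transfer, then SN2 on the methyldiazonium ion) should pick the 7-hydroxyl, a vinylogous acid para to the C4 carbonyl, because the 5-hydroxyl is locked in a hydrogen bond to C4=O and the guaiacol 4'-hydroxyl is too weakly acidic to protonate the reagent at a comparable rate without base; the neutral medium leaves C2 and both prenyl alkenes untouched.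

**Compound list**

1 | racemic homoeriodictyol, (±)-5,7-dihydroxy-2-(4-hydroxy-3-methoxyphenyl)chroman-4-one | COc1cc(C2CC(=O)c3c(O)cc(O)cc3O2)ccc1O | starting material
2 | homoeriodictyol chalcone, (E)-3-(4-hydroxy-3-methoxyphenyl)-1-(2,4,6-trihydroxyphenyl)prop-2-en-1-one | COc1cc(/C=C/C(=O)c2c(O)cc(O)cc2O)ccc1O | intermediate
3 | (2S)-homoeriodictyol | COc1cc([C@@H]2CC(=O)c3c(O)cc(O)cc3O2)ccc1O | intermediate
4 | prenyl bromide, 1-bromo-3-methylbut-2-ene | CC(C)=CCBr | starting material
5 | bis(tetrabutylammonium) hydrogen dimethylallyl diphosphate | CC(C)=CCOP(=O)([O-])OP(=O)(O)[O-].CCCC[N+](CCCC)(CCCC)CCCC.CCCC[N+](CCCC)(CCCC)CCCC | intermediate (not isolated)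
6 | dimethylallyl diphosphate triammonium salt | CC(C)=CCOP(=O)([O-])OP(=O)([O-])[O-].[NH4+].[NH4+].[NH4+] | intermediate
7 | (2S)-8-prenylhomoeriodictyol, (2S)-5,7-dihydroxy-2-(4-hydroxy-3-methoxyphenyl)-8-(3-methylbut-2-enyl)chroman-4-one | COc1cc([C@@H]2CC(=O)c3c(O)cc(O)c(CC=C(C)C)c3O2)ccc1O | intermediate (not isolated)
8 | (2S)-6,8-diprenylhomoeriodictyol, (2S)-5,7-dihydroxy-2-(4-hydroxy-3-methoxyphenyl)-6,8-bis(3-methylbut-2-enyl)chroman-4-one | COc1cc([C@@H]2CC(=O)c3c(O)c(CC=C(C)C)c(O)c(CC=C(C)C)c3O2)ccc1O | intermediate
9 | (2S)-5-hydroxy-2-(4-hydroxy-3-methoxyphenyl)-7-methoxy-6,8-bis(3-methylbut-2-enyl)chroman-4-one | COc1cc([C@@H]2CC(=O)c3c(O)c(CC=C(C)C)c(OC)c(CC=C(C)C)c3O2)ccc1O | target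

**Step count and risks**

Total step count: 5. Longest linear sequence: 4 (steps 1, 2, 4, 5); step 3 is a one-step side branch.

Steps most likely to fail:

Step 4. The second transfer may stall at the mono-prenyl stage if the soluble C6 enzyme does not turn over an acceptor that already carries a C8 side chain. The cation may also be captured at O-7 or on ring B. The fallback drops the enzymes and builds the ring-A pattern by acid-mediated nuclear prenylation, a known electrophilic C-prenylation of 5,7-dihydroxyflavanones. It sets out from 1, which is racemic, so epimerisation at C2 does not matter. Treatment with 2-methylbut-3-en-2-ol and BF3·OEt2 in dioxane at rt should give, after chromatography to remove lower-alkylated and cyclised by-products, racemic 6,8-diprenylhomoeriodictyol F1. The reaction is direct but unselective. Preparative HPLC on an amylose tris(3,5-dimethylphenylcarbamate) phase then separates 8 from (2R)-6,8-diprenylhomoeriodictyol F2, which is discarded. The route is rejoined at 8.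

Step 5. Methyl transfer may not stop at O-7: if the 7-hydroxyl, shielded by two ortho prenyl groups, reacts slowly, the unhindered 4'-hydroxyl can compete and over-methylation follows. The fallback sets out from 8 and uses a SAM-dependent flavanone 7-O-methyltransferase (naringenin 7-O-methyltransferase type) in pH 7.5 buffer. The site is then fixed by the active site and not by relative acidity, although acceptance of the diprenylated substrate may need enzyme screening. It gives 9 directly and makes no new compound.

Step 2. Uncatalysed closure of the 2',6'-dihydroxychalcone, or racemic flavanone carried over from step 1, may lower the enantiomeric purity of 3. The fallback bypasses 2. It sets out from 1, which is resolved by preparative HPLC on a polysaccharide chiral phase to give 3 and (2R)-homoeriodictyol F3. F3 is racemised back to 1 with dilute aqueous base (ring opening and reclosure) and resolved again. The route is rejoined at 3.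

**Further compounds**

F1 | step 4 | racemic 6,8-diprenylhomoeriodictyol | COc1cc(C2CC(=O)c3c(O)c(CC=C(C)C)c(O)c(CC=C(C)C)c3O2)ccc1O
F2 | step 4 | (2R)-6,8-diprenylhomoeriodictyol | COc1cc([C@H]2CC(=O)c3c(O)c(CC=C(C)C)c(O)c(CC=C(C)C)c3O2)ccc1O
F0 | step 5 | none | none
F3 | step 2 | (2R)-homoeriodictyol | COc1cc([C@H]2CC(=O)c3c(O)cc(O)cc3O2)ccc1O
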